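All runs come from a simulation with made-up constants; noise was put on by code.

**Late shares.** Late in both runs, at 18 min, part of the charge has not become product: the birch run holds 33.7 % of its charge as product, and the alder run, charged twice as heavily, holds 28.2 %.

| flask | starting material | time |
|---|---|---|
| birch | 0.800 M |  |
| alder | 1.60 M |  |
| oak | 0.320 M | 18 min |

- birch run (time / min: [product] / M): 0.72: 0.0369; 1.6: 0.0797; 3.6: 0.1472; 8.0: 0.2188; 18: 0.2696
- alder run (time / min: [product] / M): 0.72: 0.0594; 1.6: 0.1210; 3.6: 0.2314; 8.0: 0.3666; 18: 0.4517

(each reading ± 0.002 M)

* apparent order in [starting material] of the starting rate, round the charge of the birch run (the rate where two percent of its starting material have turned into product) (one fixed amount of product, the same in the runs compared)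
* product in the oak run at 18 min, as a share of the starting material charged
* which of these the readings show (the product binds the substrate / the substrate is lost by itself / the substrate pairs with itself / two substrates go astray together)

- Overall: starting material -> product.
- Constant volume, constant temperature.
- Bound and free are read together.
- An order is taken over about fifteen percent of the charge, up and down.

**Two extremes.** Suppose first that each molecule goes its way alone. Then the share stays put when the charge changes, and the starting rate follows the charge, with order 1. Suppose instead that starting material is so strongly held in pairs, the idle substrate dimer, in fast balance (a pre-equilibrium), that free starting material follows the square root of the charge. The order is then 0.5. The first readings give a rough order of 0.687, lower than the lone case and higher than the paired one, so I take it that the substrate pairs with itself, with part of each charge held back from the first reading on.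

**Odds line.** Follow one molecule at 18 min: it is in product, free, or in a pair. You can read the odds against product, leftover per product, as 1.97 in the birch run and 2.54 in the alder run. Near balance, free starting material goes with product and pairs go with its square, so these odds climb on a straight line with the product made. The two runs give 3.16 M⁻¹, the pairing slope: the rise of the odds per M of product. The line's foot, the odds of a lone molecule, reads 1.12.

**Oak estimate.** I assume the oak run stands as near its end at 18 min as the other two. Its charge then meets the line at a share of 39.7 %. That is below the lone-molecule share of 47.3 % and above the birch share. The forecast gives order 0.71, a share of 44 %, higher than mine, and the substrate pairs with itself: “A sublinear rate from the outset points to self-pairing”.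

**Result.** The flask gives order 0.72, a share of 39.5 % in the oak run, and the substrate pairs with itself.

    starting material ⇌ product (0.1362 min⁻¹, 0.1542 min⁻¹)
    2 starting material ⇌ idle substrate dimer, settled at all times (1.110 M⁻¹)

The fit with the main steps alone put the oak run at 29.3 %. At the oak run's share, its odds against product read 1.53, and the line with the pairing slope gives 1.52 at that product.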